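Ring B is taken apart across C5–C6 and C9–C10: its vicinal C5 methine (isopropenyl) and quaternary C10 (methyl, C1 chain), with the C7 oxygen 1,4 to C10, map onto the adduct of a 2-silyloxybutadiene and an (E)-α-methyl enal. One catalytic asymmetric Diels–Alder reaction therefore closes ring B, sets both stereocentres and leaves a C7 silyl enol ether and a C10 formyl group as handles. Its precursors are achiral (E)-2,4-dimethylpenta-2,4-dienal and 2-(triisopropylsilyloxy)butadiene, one step each from commercial materials. The formyl group is then extended to the propanoate, the enol ether is turned into the C8=C9 enone, and ring C is annulated in one operation with a tetronate-derived sulfone.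

Key step: step 3

Remark on the chemistry: atom labels follow abietane numbering (C1–C3 acid chain, C5 to C10 ring B, C11–C14 the substituted carbons of ring C); the (S)-configured catalyst is chosen from the accepted formyl C–H···O binding model for α-substituted enals, which predicts attack on the C10 face leading to the (5S,10S) target.

Step 1
Reactants: 1 methacrolein; 2 2-(triphenylphosphoranylidene)propanal
Product: 3 (2E)-2,4-dimethylpenta-2,4-dienal
Conditions: 1 (2 equiv), CH2Cl2, reflux; pentane trituration, careful distillation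
Reagents that add atoms: none
Why: Wittig olefination with a formyl-stabilised ylide is E-selective, and the ylide should react with the unhindered aldehyde 1 faster than with the α-branched product 3.

Step 2
Reactants: 4 but-3-en-2-one
Product: 5 2-(triisopropylsilyloxy)buta-1,3-diene
Conditions: i-Pr3SiOTf, Et3N, Et2O, 0 °C → rt; distillation
Reagents that add atoms: triisopropylsilyl trifluoromethanesulfonate, CC(C)[Si](OS(=O)(=O)C(F)(F)F)(C(C)C)C(C)C
Why: Soft enolisation and O-silylation of the methyl ketone (silyl triflate with amine base) is the standard silyl enol ether formation that gives the 2-silyloxydiene.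

Step 3
Reactants: 3 (2E)-2,4-dimethylpenta-2,4-dienal; 5 2-(triisopropylsilyloxy)buta-1,3-diene
Product: 6 (1R,6S)-1-methyl-6-(prop-1-en-2-yl)-4-(triisopropylsilyloxy)cyclohex-3-ene-1-carbaldehyde
Conditions: (S)-1-(2-methylphenyl)-3,3-diphenyltetrahydro-1H,3H-pyrrolo[1,2-c][1,3,2]oxazaborole (20 mol %), HNTf2 (18 mol %), 5 (2 equiv), CH2Cl2, −78 → −40 °C; Et3N quench
Reagents that add atoms: none
Why: The N-protonated oxazaborolidine binds the formyl oxygen of 3 (formyl C–H held against the ring oxygen), lowers the LUMO of the adjacent C5=C10 bond and lets the silyloxy-polarised diene add in a concerted, asynchronous [4+2] cycloaddition in which C6–C5 bonding runs ahead of C9–C10 bonding. The closest known reaction type is the cationic oxazaborolidine-catalysed enantioselective Diels–Alder reaction of 2-silyloxydienes with α-substituted enals that creates quaternary centres. Ring B is closed in this intermolecular [4+2] mode, both new σ-bonds being formed in the same step. C10 is set by the catalyst, whose phenyl group cis to the bound aldehyde shields one face of the s-trans enal so that the diene attacks the open face, and C5 follows from suprafacial addition to the (E)-alkene, which places CH3 cis and the formyl group trans to isopropenyl. Site selectivity (C5=C10 over the distal 1,1-disubstituted alkene) should come from formyl complexation, which activates the adjacent alkene inside the catalyst pocket, regioselectivity (C7 oxygen 1,4 to C10) from the nucleophilic CH2 terminus next to the silyloxy carbon meeting the β-carbon C5, and enantioface selectivity from the catalyst.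

Step 4
Reactants: 6 (1R,6S)-1-methyl-6-(prop-1-en-2-yl)-4-(triisopropylsilyloxy)cyclohex-3-ene-1-carbaldehyde; 7 tert-butyl 2-(diethoxyphosphoryl)acetate
Product: 8 tert-butyl (2E)-3-[(1S,6S)-1-methyl-6-(prop-1-en-2-yl)-4-(triisopropylsilyloxy)cyclohex-3-en-1-yl]prop-2-enoate
Conditions: NaH, THF, 0 °C → 40 °C
Reagents that add atoms: none
Why: Horner–Wadsworth–Emmons olefination of the non-enolisable neopentyl aldehyde should give the (E)-enoate and leave the silyl enol ether, the isopropenyl group and both stereocentres untouched.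

Step 5
Reactants: 8 tert-butyl (2E)-3-[(1S,6S)-1-methyl-6-(prop-1-en-2-yl)-4-(triisopropylsilyloxy)cyclohex-3-en-1-yl]prop-2-enoate
Product: 9 tert-butyl 3-[(1R,6S)-1-methyl-6-(prop-1-en-2-yl)-4-(triisopropylsilyloxy)cyclohex-3-en-1-yl]propanoate
Conditions: [(Ph3P)CuH]6 (0.5 equiv), H2O (5 equiv), degassed toluene, rt
Reagents that add atoms: none
Why: Copper hydride conjugate reduction (Stryker reagent) delivers hydride only to the β-carbon of the enoate, so the isolated isopropenyl alkene and the silyl enol ether should survive.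

Step 6
Reactants: 9 tert-butyl 3-[(1R,6S)-1-methyl-6-(prop-1-en-2-yl)-4-(triisopropylsilyloxy)cyclohex-3-en-1-yl]propanoate
Product: 10 tert-butyl 3-[(1R,6S)-1-methyl-4-oxo-6-(prop-1-en-2-yl)cyclohex-2-en-1-yl]propanoate
Conditions: Pd(OAc)2 (1.2 equiv), MeCN/DMSO, 45 °C
Reagents that add atoms: none
Why: In the Saegusa–Ito oxidation the enol ether hands C8 to divalent palladium and β-hydride elimination can only take place towards C9, so the C8=C9 enone should form regiospecifically.

Step 7
Reactants: 11 ethyl 2-isopropylacetoacetate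
Product: 13 4-hydroxy-3-(propan-2-yl)furan-2(5H)-one (3-isopropyltetronic acid), via ethyl 4-bromo-2-isopropyl-3-oxobutanoate 12 (not isolated)
Conditions: Br2 (1.05 equiv), CHCl3, 0 °C → rt, 16 h; concentrate; neat, 130 °C
Reagents that add atoms: none
Why: Bromination of the β-keto ester settles on the terminal methyl group through HBr-mediated equilibration, and on heating the ester oxygen displaces bromide with loss of bromoethane, the classical tetronic acid synthesis.

Step 8
Reactants: 13 4-hydroxy-3-(propan-2-yl)furan-2(5H)-one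
Product: 14 4-methoxy-3-(propan-2-yl)furan-2(5H)-one
Conditions: Me2SO4, K2CO3, acetone, reflux
Reagents that add atoms: dimethyl sulfate, COS(=O)(=O)OC
Why: O-Alkylation of the vinylogous acid with a hard methylating agent should give the 4-methoxy butenolide (methyl tetronate).

Step 9
Reactants: 14 4-methoxy-3-(propan-2-yl)furan-2(5H)-one
Product: 15 4-methoxy-5-(phenylsulfanyl)-3-(propan-2-yl)furan-2(5H)-one (racemic)
Conditions: LDA (commercial solution, 2.1 equiv), THF, −78 °C; PhSSPh (1.05 equiv), −78 → 0 °C; aq NH4Cl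
Reagents that add atoms: diphenyl disulfide, c1ccc(cc1)SSc1ccccc1
Why: γ-Deprotonation at C5, the only acidic site since C3 is blocked by isopropyl, gives a furanolate that the disulfide sulfenylates (enolate sulfenylation), the second equivalent of base absorbing the more acidic product.

Step 10
Reactants: 15 4-methoxy-5-(phenylsulfanyl)-3-(propan-2-yl)furan-2(5H)-one
Product: 16 4-methoxy-5-(phenylsulfonyl)-3-(propan-2-yl)furan-2(5H)-one (racemic)
Conditions: mCPBA (2.2 equiv), CH2Cl2, 0 °C → rt
Reagents that add atoms: 3-chloroperoxybenzoic acid, OOC(=O)c1cccc(Cl)c1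
Why: Peracid oxidation takes the sulfide to the sulfone, while the electron-poor tetrasubstituted butenolide alkene should not be epoxidised.

Step 11
Reactants: 10 tert-butyl 3-[(1R,6S)-1-methyl-4-oxo-6-(prop-1-en-2-yl)cyclohex-2-en-1-yl]propanoate; 16 4-methoxy-5-(phenylsulfonyl)-3-(propan-2-yl)furan-2(5H)-one
Product: 19 tert-butyl 3-[(1S,2S)-5,8-dihydroxy-7-methoxy-1-methyl-4-oxo-6-(propan-2-yl)-2-(prop-1-en-2-yl)-1,2,3,4-tetrahydronaphthalen-1-yl]propanoate, via sulfonyl lactone Michael adduct 17 (not isolated), via ring C enedione 18 (not isolated)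
Conditions: 16 (1.3 equiv), LiOt-Bu (3 equiv), THF, −78 °C; then 10, −78 °C → rt, argon; aq NH4Cl/Na2S2O4 work-up
Reagents that add atoms: none
Why: Proposed new method: LiOt-Bu deprotonates C5 of sulfone 16 to a sulfonyl-stabilised furanolate that adds through C5 to C9 of enone 10, the resulting C8 enolate closes ring C by Dieckmann attack on the lactone carbonyl, the opened lactone releases an α-sulfonyl alkoxide that expels benzenesulfinate to give the C11 ketone, and the ene-1,4-dione 18 enolises twice to the aromatic hydroquinone as the thermodynamic sink; the closest known reaction type is the Hauser–Kraus annulation of 3-(phenylsulfonyl)phthalides with cyclohexenones, from which this step differs in that the donor is a monocyclic tetronate sulfone (its 3-isopropyl and 4-methoxy groups block self-condensation), and the transient centres at C9 and C11 are erased on aromatisation while C5 and C10 are not touched.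

Step 12
Reactants: 19 tert-butyl 3-[(1S,2S)-5,8-dihydroxy-7-methoxy-1-methyl-4-oxo-6-(propan-2-yl)-2-(prop-1-en-2-yl)-1,2,3,4-tetrahydronaphthalen-1-yl]propanoate
Product: 21 3-[(1S,2S)-5,8-dihydroxy-7-methoxy-1-methyl-4-oxo-6-(propan-2-yl)-2-(prop-1-en-2-yl)-1,2,3,4-tetrahydronaphthalen-1-yl]propanoic acid (target), via tris(trimethylsilyl) derivative 20 (not isolated)
Conditions: Me3SiOTf (4 equiv), 2,6-lutidine (6 equiv), CH2Cl2, 0 °C → rt; then MeOH, aq citric acid, 0 °C, argon
Reagents that add atoms: none
Why: Silyl triflate-mediated tert-butyl ester cleavage (loss of 2-methylpropene from the O-silylated ester) under amine buffering avoids the protic acid that would protonate the isopropenyl group, and mild aqueous acid then hydrolyses the silyl ester and aryl silyl ethers.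

Compound list
1 | methacrolein (2-methylprop-2-enal) | C=C(C)C=O | starting material
2 | 2-(triphenylphosphoranylidene)propanal | CC(C=O)=P(c1ccccc1)(c1ccccc1)c1ccccc1 | starting material
3 | (2E)-2,4-dimethylpenta-2,4-dienal | C=C(C)/C=C(\C)C=O | intermediate
4 | but-3-en-2-one | C=CC(C)=O | starting material
5 | 2-(triisopropylsilyloxy)buta-1,3-diene | C=CC(=C)O[Si](C(C)C)(C(C)C)C(C)C | intermediate
6 | (1R,6S)-1-methyl-6-(prop-1-en-2-yl)-4-(triisopropylsilyloxy)cyclohex-3-ene-1-carbaldehyde | C=C(C)[C@@H]1CC(O[Si](C(C)C)(C(C)C)C(C)C)=CC[C@@]1(C)C=O | intermediate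
7 | tert-butyl 2-(diethoxyphosphoryl)acetate | CCOP(=O)(CC(=O)OC(C)(C)C)OCC | starting material
8 | tert-butyl (2E)-3-[(1S,6S)-1-methyl-6-(prop-1-en-2-yl)-4-(triisopropylsilyloxy)cyclohex-3-en-1-yl]prop-2-enoate | C=C(C)[C@@H]1CC(O[Si](C(C)C)(C(C)C)C(C)C)=CC[C@@]1(C)/C=C/C(=O)OC(C)(C)C | intermediate
9 | tert-butyl 3-[(1R,6S)-1-methyl-6-(prop-1-en-2-yl)-4-(triisopropylsilyloxy)cyclohex-3-en-1-yl]propanoate | C=C(C)[C@@H]1CC(O[Si](C(C)C)(C(C)C)C(C)C)=CC[C@@]1(C)CCC(=O)OC(C)(C)C | intermediate
10 | tert-butyl 3-[(1R,6S)-1-methyl-4-oxo-6-(prop-1-en-2-yl)cyclohex-2-en-1-yl]propanoate | C=C(C)[C@@H]1CC(=O)C=C[C@@]1(C)CCC(=O)OC(C)(C)C | intermediate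
11 | ethyl 2-isopropylacetoacetate (racemic) | CCOC(=O)C(C(C)C)C(C)=O | starting material
12 | ethyl 4-bromo-2-isopropyl-3-oxobutanoate | CCOC(=O)C(C(C)C)C(=O)CBr | intermediate (not isolated)
13 | 4-hydroxy-3-(propan-2-yl)furan-2(5H)-one | CC(C)C1=C(O)COC1=O | intermediate
14 | 4-methoxy-3-(propan-2-yl)furan-2(5H)-one | COC1=C(C(C)C)C(=O)OC1 | intermediate
15 | 4-methoxy-5-(phenylsulfanyl)-3-(propan-2-yl)furan-2(5H)-one (racemic) | COC1=C(C(C)C)C(=O)OC1Sc1ccccc1 | intermediate
16 | 4-methoxy-5-(phenylsulfonyl)-3-(propan-2-yl)furan-2(5H)-one (racemic) | COC1=C(C(C)C)C(=O)OC1S(=O)(=O)c1ccccc1 | intermediate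
17 | tert-butyl 3-[(1S,6S)-2-[3-methoxy-5-oxo-2-(phenylsulfonyl)-4-(propan-2-yl)-2,5-dihydrofuran-2-yl]-1-methyl-4-oxo-6-(prop-1-en-2-yl)cyclohexyl]propanoate (epimers at the two new centres) | C=C(C)[C@@H]1CC(=O)CC(C2(S(=O)(=O)c3ccccc3)OC(=O)C(C(C)C)=C2OC)[C@@]1(C)CCC(=O)OC(C)(C)C | intermediate (not isolated)
18 | tert-butyl 3-[(1S,2S)-7-methoxy-1-methyl-4,5,8-trioxo-6-(propan-2-yl)-2-(prop-1-en-2-yl)-1,2,3,4,4a,5,8,8a-octahydronaphthalen-1-yl]propanoate | C=C(C)[C@@H]1CC(=O)C2C(=O)C(C(C)C)=C(OC)C(=O)C2[C@@]1(C)CCC(=O)OC(C)(C)C | intermediate (not isolated)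
19 | tert-butyl 3-[(1S,2S)-5,8-dihydroxy-7-methoxy-1-methyl-4-oxo-6-(propan-2-yl)-2-(prop-1-en-2-yl)-1,2,3,4-tetrahydronaphthalen-1-yl]propanoate | C=C(C)[C@@H]1CC(=O)c2c(O)c(C(C)C)c(OC)c(O)c2[C@@]1(C)CCC(=O)OC(C)(C)C | intermediate
20 | trimethylsilyl 3-[(1S,2S)-7-methoxy-1-methyl-4-oxo-6-(propan-2-yl)-2-(prop-1-en-2-yl)-5,8-bis(trimethylsilyloxy)-1,2,3,4-tetrahydronaphthalen-1-yl]propanoate | C=C(C)[C@@H]1CC(=O)c2c(O[Si](C)(C)C)c(C(C)C)c(OC)c(O[Si](C)(C)C)c2[C@@]1(C)CCC(=O)O[Si](C)(C)C | intermediate (not isolated)
21 | 3-[(1S,2S)-5,8-dihydroxy-7-methoxy-1-methyl-4-oxo-6-(propan-2-yl)-2-(prop-1-en-2-yl)-1,2,3,4-tetrahydronaphthalen-1-yl]propanoic acid | C=C(C)[C@@H]1CC(=O)c2c(O)c(C(C)C)c(OC)c(O)c2[C@@]1(C)CCC(=O)O | target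

Total step count: 12. Longest linear sequence: 7 steps (steps 1, 3, 4, 5, 6, 11, 12).

Steps most likely to fail

Step 11 (the labelled step). The fully substituted sulfonyl carbanion must add to C9 next to the quaternary C10. This addition may be slow and reversible, so that the donor decays first. Ring closure onto the electron-rich lactone carbonyl may also stall. The fallback uses established reaction types only, sets out from 14 and 10 and comes back at 19. Silylation of 14 (t-BuMe2SiOTf, Et3N, CH2Cl2, 0 °C) should give the silyloxyfuran tert-butyl{[4-methoxy-3-(propan-2-yl)furan-2-yl]oxy}dimethylsilane F1. A vinylogous Mukaiyama–Michael addition of F1 to 10 (catalytic t-BuMe2SiOTf, CH2Cl2, −78 °C, dilute acid work-up) joins the unencumbered furan C5 to C9. It should give the keto lactone tert-butyl 3-[(1S,6S)-2-[3-methoxy-5-oxo-4-(propan-2-yl)-2,5-dihydrofuran-2-yl]-1-methyl-4-oxo-6-(prop-1-en-2-yl)cyclohexyl]propanoate F2 as a mixture at the two new centres. KOt-Bu in THF under equilibrating conditions then lets the C8 enolate acylate itself with the lactone (Dieckmann-type closure of ring C). The expected product is tert-butyl 3-[(1S,2S)-8-hydroxy-7-methoxy-1-methyl-4,5-dioxo-6-(propan-2-yl)-2-(prop-1-en-2-yl)-1,2,3,4,4a,5,8,8a-octahydronaphthalen-1-yl]propanoate F3. Dess–Martin oxidation of its C11 carbinol (buffered, reductive Na2S2O4 work-up) gives enedione 18, which enolises to 19.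

Step 3. The diene may add to the distal 1,1-disubstituted alkene of 3 through its vinylogous δ-carbon. Alternatively the trisubstituted enal may react so slowly that facial selectivity erodes. The fallback keeps the same two bonds and ring closure but carries the isopropenyl group as an acetyl group, so that no second alkene is present and the dienophile is doubly activated. It sets out from 2 and 5 and comes back at 8. Wittig reaction of 2 with aqueous methylglyoxal should give (2E)-2-methyl-4-oxopent-2-enal F4. The same oxazaborolidinium-catalysed cycloaddition with 5 should give (1R,6R)-6-acetyl-1-methyl-4-(triisopropylsilyloxy)cyclohex-3-ene-1-carbaldehyde F5. Horner–Wadsworth–Emmons reaction of the aldehyde with 7 (LiCl, i-Pr2NEt, MeCN) should give tert-butyl (2E)-3-[(1S,6R)-6-acetyl-1-methyl-4-(triisopropylsilyloxy)cyclohex-3-en-1-yl]prop-2-enoate F6. Wittig methylenation of the methyl ketone (Ph3P=CH2, THF, 0 °C) then returns 8.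

Step 6. The bulky silyl enol ether may transfer to divalent palladium too slowly. Allylic palladation of the isopropenyl group, or hydrolysis to the saturated ketone with loss of the regiochemical information, could then compete. The fallback sets out from 9 and comes back at 10. N-Bromosuccinimide in THF at −78 °C should brominate C8 of the enol ether regiospecifically to tert-butyl 3-[(1R,6S)-3-bromo-1-methyl-4-oxo-6-(prop-1-en-2-yl)cyclohexyl]propanoate F7. Li2CO3/LiBr in DMF at 110 °C then removes HBr towards C9, the only side that carries a β-hydrogen, to give 10.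

Further compounds
F1 | step 11 | tert-butyl{[4-methoxy-3-(propan-2-yl)furan-2-yl]oxy}dimethylsilane | COc1coc(O[Si](C)(C)C(C)(C)C)c1C(C)C
F2 | step 11 | tert-butyl 3-[(1S,6S)-2-[3-methoxy-5-oxo-4-(propan-2-yl)-2,5-dihydrofuran-2-yl]-1-methyl-4-oxo-6-(prop-1-en-2-yl)cyclohexyl]propanoate | C=C(C)[C@@H]1CC(=O)CC(C2OC(=O)C(C(C)C)=C2OC)[C@@]1(C)CCC(=O)OC(C)(C)C
F3 | step 11 | tert-butyl 3-[(1S,2S)-8-hydroxy-7-methoxy-1-methyl-4,5-dioxo-6-(propan-2-yl)-2-(prop-1-en-2-yl)-1,2,3,4,4a,5,8,8a-octahydronaphthalen-1-yl]propanoate | C=C(C)[C@@H]1CC(=O)C2C(=O)C(C(C)C)=C(OC)C(O)C2[C@@]1(C)CCC(=O)OC(C)(C)C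
F4 | step 3 | (2E)-2-methyl-4-oxopent-2-enal | CC(=O)/C=C(\C)C=O
F5 | step 3 | (1R,6R)-6-acetyl-1-methyl-4-(triisopropylsilyloxy)cyclohex-3-ene-1-carbaldehyde | CC(=O)[C@@H]1CC(O[Si](C(C)C)(C(C)C)C(C)C)=CC[C@@]1(C)C=O
F6 | step 3 | tert-butyl (2E)-3-[(1S,6R)-6-acetyl-1-methyl-4-(triisopropylsilyloxy)cyclohex-3-en-1-yl]prop-2-enoate | CC(=O)[C@@H]1CC(O[Si](C(C)C)(C(C)C)C(C)C)=CC[C@@]1(C)/C=C/C(=O)OC(C)(C)C
F7 | step 6 | tert-butyl 3-[(1R,6S)-3-bromo-1-methyl-4-oxo-6-(prop-1-en-2-yl)cyclohexyl]propanoate | C=C(C)[C@@H]1CC(=O)C(Br)C[C@@]1(C)CCC(=O)OC(C)(C)C
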